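**Plan**

- Feature: number each terminal ring C1 (acyl carbon), C2, C3 (CMe2), C4, C5 (bridge carbon), C6. Ring A (butanoyl) and ring C (propanoyl) are then each a folded chain acyl–C1–C6–C5–C4–C3–C2 with C2 at the carboxyl level and C1 between two carbonyls. The quaternary C3 stops any O-cyclised isomer from aromatising, so one base treatment can close both rings by C1–C2 Claisen condensation.
- Retrosynthetic cuts, in order: the aryl–butanoyl bond on central ring B; the C1–C2 bond of rings A and C; the C4–C5 bond of each arm (acylation by one molecule of dimethyl 2,2-dimethylmalonate per arm); the bond from each future bridge carbon (an aryl aldehyde carbon) to C5 (lateral isoxazole anion).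
- Forward: ring B is there from the start as tribenzylated phloroglucinaldehyde. The propyl-isoxazole arm is added and deoxygenated, ring B is formylated again, and the ethyl-isoxazole arm is added and deoxygenated. Both arms are acylated in one operation and unmasked to the bis(triketo ester), rings A and C close together, and debenzylation and C-butanoylation of ring B finish the synthesis.
- Stereochemistry: the target has no stereocentre. The carbinol centres (11, 16) are removed by deoxygenation and the C5 centres (20 to 22) vanish on enolisation, so no stereocontrol is needed.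

Key step: step 11

Remark: the terminal triones are drawn as one enol tautomer; compounds with transient or enolisable stereocentres (11, 16, 20 to 22) are racemates or diastereomer mixtures and their SMILES carry no configuration.

**Step 1**
Reactants: 1 2,4,6-trihydroxybenzaldehyde
Product: 2 2,4,6-tris(benzyloxy)benzaldehyde
Conditions: BnBr (3.3 equiv), K2CO3 (4 equiv), DMF, 60 °C
Reagents that add atoms: benzyl bromide, BrCc1ccccc1
Why: Williamson etherification of the three phenols; the formyl group lowers the carbon nucleophilicity of the ring, so O-benzylation should prevail.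

**Step 2**
Reactants: 3 1-nitrobutane; 4 propyne
Product: 6 5-methyl-3-propylisoxazole, via butanenitrile oxide 5 (not isolated)
Conditions: PhNCO (2.1 equiv), Et3N (cat.), propyne (excess), toluene, sealed vessel, rt
Reagents that add atoms: none
Why: Mukaiyama–Hoshino dehydration of the primary nitroalkane gives the nitrile oxide, whose 1,3-dipolar cycloaddition to a terminal alkyne puts the alkyne substituent at C5, so the propyl group sits on C3, the carbon that later becomes the butanoyl carbonyl.

**Step 3**
Reactants: 7 1-nitropropane; 4 propyne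
Product: 9 3-ethyl-5-methylisoxazole, via propanenitrile oxide 8 (not isolated)
Conditions: PhNCO (2.1 equiv), Et3N (cat.), propyne (excess), toluene, sealed vessel, rt
Reagents that add atoms: none
Why: the same Mukaiyama–Hoshino nitrile oxide generation and regioselective 1,3-dipolar cycloaddition, here fixing ethyl on C3 for the propanoyl arm.

**Step 4**
Reactants: 6 5-methyl-3-propylisoxazole; 2 2,4,6-tris(benzyloxy)benzaldehyde
Product: 11 racemic 2-(3-propylisoxazol-5-yl)-1-[2,4,6-tris(benzyloxy)phenyl]ethanol, via (3-propylisoxazol-5-yl)methyllithium 10 (not isolated)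
Conditions: LiN(iPr)2 (1.1 equiv), THF, −78 °C; then 2, −78 °C; AcOH
Reagents that add atoms: none
Why: lateral lithiation of a 3,5-dialkylisoxazole occurs at the C5 methyl group and the carbanion adds 1,2 to the aldehyde; the carbinol centre forms as a racemate and is removed in step 5.

**Step 5**
Reactants: 11 racemic 2-(3-propylisoxazol-5-yl)-1-[2,4,6-tris(benzyloxy)phenyl]ethanol
Product: 12 3-propyl-5-{2-[2,4,6-tris(benzyloxy)phenyl]ethyl}isoxazole
Conditions: Et3SiH (5 equiv), TFA, CH2Cl2, −20 to 0 °C, high dilution
Reagents that add atoms: none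
Why: ionic hydrogenation (benzylic deoxygenation): the trialkoxybenzylic alcohol ionises in TFA and the cation, or the styrene in equilibrium with it, takes hydride from the silane, which is used in excess to outrun Friedel–Crafts capture by another arene.

**Step 6**
Reactants: 12 3-propyl-5-{2-[2,4,6-tris(benzyloxy)phenyl]ethyl}isoxazole
Product: 14 2,4,6-tris(benzyloxy)-3-[2-(3-propylisoxazol-5-yl)ethyl]benzaldehyde, via aryl dimethyliminium chloride 13 (not isolated)
Conditions: POCl3 (1.5 equiv), DMF, 0 to 40 °C; then H2O, rt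
Reagents that add atoms: N,N-dimethylformamide, CN(C)C=O (formyl carbon); water, O (carbonyl oxygen)
Why: Vilsmeier–Haack formylation at one of the two equivalent ring positions activated by the benzyloxy groups; the new formyl group deactivates the ring against a second attack and the isoxazole is inert.

**Step 7**
Reactants: 9 3-ethyl-5-methylisoxazole; 14 2,4,6-tris(benzyloxy)-3-[2-(3-propylisoxazol-5-yl)ethyl]benzaldehyde
Product: 16 racemic 2-(3-ethylisoxazol-5-yl)-1-{2,4,6-tris(benzyloxy)-3-[2-(3-propylisoxazol-5-yl)ethyl]phenyl}ethanol, via (3-ethylisoxazol-5-yl)methyllithium 15 (not isolated)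
Conditions: LiN(iPr)2 (1.2 equiv), THF, −78 °C; then 14, −78 °C; AcOH
Reagents that add atoms: none
Why: lateral lithiation at the C5 methyl group and 1,2-addition to the aldehyde, which is faster than proton exchange with the CH2 next to the first isoxazole; the racemic carbinol centre is removed in step 8.

**Step 8**
Reactants: 16 racemic 2-(3-ethylisoxazol-5-yl)-1-{2,4,6-tris(benzyloxy)-3-[2-(3-propylisoxazol-5-yl)ethyl]phenyl}ethanol
Product: 17 1,3,5-tris(benzyloxy)-2-[2-(3-propylisoxazol-5-yl)ethyl]-4-[2-(3-ethylisoxazol-5-yl)ethyl]benzene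
Conditions: Et3SiH (5 equiv), TFA, CH2Cl2, −20 to 0 °C
Reagents that add atoms: none
Why: ionic hydrogenation of the second trialkoxybenzylic alcohol, as in step 5; ring B now has a single, flanked free position, which lowers the risk of arene alkylation further.

**Step 9**
Reactants: 17 1,3,5-tris(benzyloxy)-2-[2-(3-propylisoxazol-5-yl)ethyl]-4-[2-(3-ethylisoxazol-5-yl)ethyl]benzene; 18 dimethyl 2,2-dimethylmalonate (two molecules are taken up, one by each arm)
Product: 20 1,3,5-tris(benzyloxy)-2-[5-methoxy-4,4-dimethyl-3,5-dioxo-2-(3-propylisoxazol-5-yl)pentyl]-4-[2-(3-ethylisoxazol-5-yl)-5-methoxy-4,4-dimethyl-3,5-dioxopentyl]benzene (diastereomer mixture), via dilithiated bis-isoxazole 19 (not isolated)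
Conditions: LiN(iPr)2 (4.4 equiv), THF, −78 °C; then transfer by cannula into 18 (6 equiv) in THF, −78 to −20 °C; AcOH
Reagents that add atoms: dimethyl 2,2-dimethylmalonate (the second molecule of 18, which acylates the second arm), COC(=O)C(C)(C)C(=O)OC
Why: twofold lateral lithiation at the CH2 next to each isoxazole C5 and Claisen-type C-acylation of each carbanion by one molecule of a diester that has no alpha hydrogen and is kept in excess so that it reacts at one ester group only; each new ketone is at once deprotonated at C5 by the extra base, which shields it from further attack, and the two C5 centres are enolisable so their configuration does not matter.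

**Step 10**
Reactants: 20 the bis(isoxazolyl keto ester) of step 9
Product: 22 1,3,5-tris(benzyloxy)-2-[5-methoxy-4,4-dimethyl-3,5-dioxo-2-(3-oxohexanoyl)pentyl]-4-[5-methoxy-4,4-dimethyl-3,5-dioxo-2-(3-oxopentanoyl)pentyl]benzene (diastereomer mixture), via bis-enaminone 21 (not isolated)
Conditions: Mo(CO)6 (2 equiv), MeCN/H2O, 80 °C; then 1 M HCl, THF, rt
Reagents that add atoms: water, O (oxygen of the two new ketones)
Why: reductive N–O cleavage of isoxazoles by Mo(CO)6 in wet acetonitrile spares benzyl ethers, ketones and esters and gives the vinylogous amides, which dilute acid hydrolyses to the 1,3-diketones; the C4 ketone, flanked by a quaternary and a tertiary carbon, should resist condensation with the enamine nitrogen.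

**Step 11**
Reactants: 22 the bis(triketo ester) of step 10
Product: 23 1,3,5-tris(benzyloxy)-2-[(5-butanoyl-2,4-dihydroxy-3,3-dimethyl-6-oxocyclohexa-1,4-dien-1-yl)methyl]-4-[(2,4-dihydroxy-3,3-dimethyl-6-oxo-5-propanoylcyclohexa-1,4-dien-1-yl)methyl]benzene
Conditions: NaOMe (6 equiv), MeOH, 0 to 50 °C; then 1 M HCl
Reagents that add atoms: none
Why: Methoxide converts each arm into its dianion (C5 and C1 deprotonated), and the C1 carbanion, flanked by the acyl and C6 carbonyls, adds to the C2 ester carbonyl and expels methoxide, after which deprotonation of the very acidic 2-acyl-1,3,5-trione removes the product from the equilibrium. The closest known reaction type is the Claisen (Dieckmann-type) cyclisation of 3,5,7-triketo esters to acylphloroglucinols and of keto esters with a quaternary alpha carbon to 4,4-dimethylcyclohexane-1,3-diones. Ring A and ring C each close in the 6-exo-trig mode, the enolate carbon C1 attacking the exocyclic ester carbonyl C2. No stereocentre is created, and the two C5 centres of 22 become sp2 in the enolised product. The step needs C- over O-acylation and the right nucleophilic carbon: only C1 can reach C2 through a six-membered transition state (C5 would close a four-membered ring), an enol lactone from O-attack cannot aromatise because C3 is quaternary and is reopened by methoxide, and the enolate character of the C4–C6 unit together with the steric shielding of C4 guards against retro-Claisen scission. The benzyl ethers keep ring B out of the reaction, so that no chromene forms with the arm ketones and no phenoxide can expel a bridge.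

**Step 12**
Reactants: 23 the tribenzyl ether of step 11
Product: 24 2-[(5-butanoyl-2,4-dihydroxy-3,3-dimethyl-6-oxocyclohexa-1,4-dien-1-yl)methyl]-4-[(2,4-dihydroxy-3,3-dimethyl-6-oxo-5-propanoylcyclohexa-1,4-dien-1-yl)methyl]benzene-1,3,5-triol
Conditions: H2 (1 atm), 10% Pd/C, EtOAc/MeOH, rt
Reagents that add atoms: none
Why: hydrogenolysis of aryl benzyl ethers over palladium; the enolised acyl triones are vinylogous acids and should not be reduced at ambient pressure.

**Step 13**
Reactants: 24 the triphenol of step 12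
Product: 25 1-{3-[(5-butanoyl-2,4-dihydroxy-3,3-dimethyl-6-oxocyclohexa-1,4-dien-1-yl)methyl]-5-[(2,4-dihydroxy-3,3-dimethyl-6-oxo-5-propanoylcyclohexa-1,4-dien-1-yl)methyl]-2,4,6-trihydroxyphenyl}butan-1-one (CNP0373153.0)
Conditions: butanoyl chloride (1.5 equiv), TiCl4 (6 equiv), CH2Cl2, 0 °C to rt; then 1 M HCl
Reagents that add atoms: butanoyl chloride, CCCC(=O)Cl
Why: Friedel–Crafts acylation (TiCl4-mediated ortho-acylation of a phenol) at the only unsubstituted carbon of the molecule, the C–H of phloroglucinol ring B, while the enolic oxygens of rings A and C are held as titanium chelates and any enol ester formed is cleaved on acidic work-up.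

**Compound list**

1 | 2,4,6-trihydroxybenzaldehyde | O=Cc1c(O)cc(O)cc1O | starting material
2 | 2,4,6-tris(benzyloxy)benzaldehyde | O=Cc1c(OCc2ccccc2)cc(OCc2ccccc2)cc1OCc1ccccc1 | intermediate
3 | 1-nitrobutane | CCCC[N+](=O)[O-] | starting material
4 | propyne | CC#C | starting material
5 | butanenitrile oxide | CCCC#[N+][O-] | intermediate (not isolated)
6 | 5-methyl-3-propylisoxazole | CCCc1cc(C)on1 | intermediate
7 | 1-nitropropane | CCC[N+](=O)[O-] | starting material
8 | propanenitrile oxide | CCC#[N+][O-] | intermediate (not isolated)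
9 | 3-ethyl-5-methylisoxazole | CCc1cc(C)on1 | intermediate
10 | (3-propylisoxazol-5-yl)methyllithium | [Li]Cc1cc(CCC)no1 | intermediate (not isolated)
11 | racemic 2-(3-propylisoxazol-5-yl)-1-[2,4,6-tris(benzyloxy)phenyl]ethanol | CCCc1cc(CC(O)c2c(OCc3ccccc3)cc(OCc3ccccc3)cc2OCc2ccccc2)on1 | intermediate
12 | 3-propyl-5-{2-[2,4,6-tris(benzyloxy)phenyl]ethyl}isoxazole | CCCc1cc(CCc2c(OCc3ccccc3)cc(OCc3ccccc3)cc2OCc2ccccc2)on1 | intermediate
13 | {2,4,6-tris(benzyloxy)-3-[2-(3-propylisoxazol-5-yl)ethyl]benzylidene}dimethylammonium chloride | CCCc1cc(CCc2c(OCc3ccccc3)cc(OCc3ccccc3)c(C=[N+](C)C)c2OCc2ccccc2)on1.[Cl-] | intermediate (not isolated)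
14 | 2,4,6-tris(benzyloxy)-3-[2-(3-propylisoxazol-5-yl)ethyl]benzaldehyde | CCCc1cc(CCc2c(OCc3ccccc3)cc(OCc3ccccc3)c(C=O)c2OCc2ccccc2)on1 | intermediate
15 | (3-ethylisoxazol-5-yl)methyllithium | [Li]Cc1cc(CC)no1 | intermediate (not isolated)
16 | racemic 2-(3-ethylisoxazol-5-yl)-1-{2,4,6-tris(benzyloxy)-3-[2-(3-propylisoxazol-5-yl)ethyl]phenyl}ethanol | CCCc1cc(CCc2c(OCc3ccccc3)cc(OCc3ccccc3)c(C(O)Cc3cc(CC)no3)c2OCc2ccccc2)on1 | intermediate
17 | 1,3,5-tris(benzyloxy)-2-[2-(3-propylisoxazol-5-yl)ethyl]-4-[2-(3-ethylisoxazol-5-yl)ethyl]benzene | CCCc1cc(CCc2c(OCc3ccccc3)cc(OCc3ccccc3)c(CCc3cc(CC)no3)c2OCc2ccccc2)on1 | intermediate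
18 | dimethyl 2,2-dimethylmalonate | COC(=O)C(C)(C)C(=O)OC | starting material
19 | dilithio derivative of 17, lithiated at each CH2 next to an isoxazole C5 | CCCc1cc(C([Li])Cc2c(OCc3ccccc3)cc(OCc3ccccc3)c(CC([Li])c3cc(CC)no3)c2OCc2ccccc2)on1 | intermediate (not isolated)
20 | 1,3,5-tris(benzyloxy)-2-[5-methoxy-4,4-dimethyl-3,5-dioxo-2-(3-propylisoxazol-5-yl)pentyl]-4-[2-(3-ethylisoxazol-5-yl)-5-methoxy-4,4-dimethyl-3,5-dioxopentyl]benzene (diastereomer mixture) | CCCc1cc(C(Cc2c(OCc3ccccc3)cc(OCc3ccccc3)c(CC(C(=O)C(C)(C)C(=O)OC)c3cc(CC)no3)c2OCc2ccccc2)C(=O)C(C)(C)C(=O)OC)on1 | intermediate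
21 | 1,3,5-tris(benzyloxy)-2-[2-((Z)-3-aminohex-2-enoyl)-5-methoxy-4,4-dimethyl-3,5-dioxopentyl]-4-[2-((Z)-3-aminopent-2-enoyl)-5-methoxy-4,4-dimethyl-3,5-dioxopentyl]benzene (diastereomer mixture) | CCC/C(N)=C/C(=O)C(Cc1c(OCc2ccccc2)cc(OCc2ccccc2)c(CC(C(=O)/C=C(\N)CC)C(=O)C(C)(C)C(=O)OC)c1OCc1ccccc1)C(=O)C(C)(C)C(=O)OC | intermediate (not isolated)
22 | 1,3,5-tris(benzyloxy)-2-[5-methoxy-4,4-dimethyl-3,5-dioxo-2-(3-oxohexanoyl)pentyl]-4-[5-methoxy-4,4-dimethyl-3,5-dioxo-2-(3-oxopentanoyl)pentyl]benzene (diastereomer mixture) | CCCC(=O)CC(=O)C(Cc1c(OCc2ccccc2)cc(OCc2ccccc2)c(CC(C(=O)CC(=O)CC)C(=O)C(C)(C)C(=O)OC)c1OCc1ccccc1)C(=O)C(C)(C)C(=O)OC | intermediate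
23 | 1,3,5-tris(benzyloxy)-2-[(5-butanoyl-2,4-dihydroxy-3,3-dimethyl-6-oxocyclohexa-1,4-dien-1-yl)methyl]-4-[(2,4-dihydroxy-3,3-dimethyl-6-oxo-5-propanoylcyclohexa-1,4-dien-1-yl)methyl]benzene | CCCC(=O)C1=C(O)C(C)(C)C(O)=C(Cc2c(OCc3ccccc3)cc(OCc3ccccc3)c(CC3=C(O)C(C)(C)C(O)=C(C(=O)CC)C3=O)c2OCc2ccccc2)C1=O | intermediate
24 | 2-[(5-butanoyl-2,4-dihydroxy-3,3-dimethyl-6-oxocyclohexa-1,4-dien-1-yl)methyl]-4-[(2,4-dihydroxy-3,3-dimethyl-6-oxo-5-propanoylcyclohexa-1,4-dien-1-yl)methyl]benzene-1,3,5-triol | CCCC(=O)C1=C(O)C(C)(C)C(O)=C(Cc2c(O)cc(O)c(CC3=C(O)C(C)(C)C(O)=C(C(=O)CC)C3=O)c2O)C1=O | intermediate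
25 | 1-{3-[(5-butanoyl-2,4-dihydroxy-3,3-dimethyl-6-oxocyclohexa-1,4-dien-1-yl)methyl]-5-[(2,4-dihydroxy-3,3-dimethyl-6-oxo-5-propanoylcyclohexa-1,4-dien-1-yl)methyl]-2,4,6-trihydroxyphenyl}butan-1-one (CNP0373153.0) | CCCC(=O)C1=C(O)C(C)(C)C(O)=C(Cc2c(O)c(CC3=C(O)C(C)(C)C(O)=C(C(=O)CC)C3=O)c(O)c(C(=O)CCC)c2O)C1=O | target

**Step count and risks**

Total step count: 13. Longest linear sequence: 11 steps (steps 1, 4, 5, 6, 7, 8, 9, 10, 11, 12, 13).

The three steps most likely to fail:

1. Step 11. Methoxide may cleave the C3–C4 bond (retro-Claisen at a keto ester that cannot enolise towards C3) before C1 reaches the ester, or the reaction may stop after one ring because the polyanion of the half-cyclised compound is a poor nucleophile. The fallback sets out from 17 and returns at 23; it leaves the gem-dimethyl groups out of the cyclisation substrate so that ring closure is driven by aromatisation, and adds them last. The dilithio species 19 made from 17 would be quenched with CO2 to give the bis(isoxazolylacetic acid) F1. CDI would convert it in the flask into the bis(acyl imidazolide) F2, which with potassium methyl malonate, MgCl2 and Et3N, followed by acidic work-up, should give the bis(beta-keto ester) F3. Mo(CO)6 in wet acetonitrile would open both isoxazoles to the bis(enaminone) F4, hydrolysed in the same flask by dilute HCl to the bis(triketo ester) lacking the methyl groups F5. Mg(OMe)2 in methanol should then bring about the classical Claisen cyclisation of a 3,5,7-triketo ester, ending irreversibly in the bis(acylphloroglucinol) F6. Twofold C-methylation of the free ring carbon of each terminal ring with MeI and NaOMe in methanol, the standard entry to filicinic acids, would give 23.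

2. Step 13. The acid chloride may acylate the enolic and phenolic oxygens instead of carbon, and TiCl4 may promote heterolysis of the methylene bridges with scrambling of the ring units. The fallback sets out from 24 and returns at 25; it uses a nitrile as the acyl source (Houben–Hoesch reaction), which cannot acylate oxygen and stops at a deactivated iminium salt. Treatment of 24 with butanenitrile, ZnCl2 and dry HCl in Et2O at 0 °C should give the ketiminium chloride F7, and warming in water would hydrolyse it to 25.

3. Step 9. Attack of the hindered secondary carbanions on the hindered ester may be slow, so that proton transfer from the first acylated arm quenches the second carbanion and acylation stops at one arm, or one diester may be attacked at both ester groups and link two carbanions. The fallback sets out from 17 and returns at 20; it replaces the ester by an aldehyde and adjusts the oxidation level afterwards. The dilithio species 19 would add to methyl 2,2-dimethyl-3-oxopropanoate (an aldehyde that cannot enolise, available by oxidation of methyl hydroxypivalate) to give the bis(beta-hydroxy ester) F8, and oxidation of both carbinols with Dess–Martin periodinane in CH2Cl2 would give 20.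

**Further compounds**

F1 | step 11 | 2-(3-propylisoxazol-5-yl)- and 2-(3-ethylisoxazol-5-yl)-propanoic acids joined through C3 to C2 and C4 of 1,3,5-tris(benzyloxy)benzene (diacid, diastereomer mixture) | CCCc1cc(C(Cc2c(OCc3ccccc3)cc(OCc3ccccc3)c(CC(C(=O)O)c3cc(CC)no3)c2OCc2ccccc2)C(=O)O)on1
F2 | step 11 | bis(acyl imidazolide) of F1 | CCCc1cc(C(Cc2c(OCc3ccccc3)cc(OCc3ccccc3)c(CC(C(=O)n3ccnc3)c3cc(CC)no3)c2OCc2ccccc2)C(=O)n2ccnc2)on1
F3 | step 11 | bis(beta-keto ester): 20 without the four C3 methyl groups | CCCc1cc(C(Cc2c(OCc3ccccc3)cc(OCc3ccccc3)c(CC(C(=O)CC(=O)OC)c3cc(CC)no3)c2OCc2ccccc2)C(=O)CC(=O)OC)on1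
F4 | step 11 | bis((Z)-enaminone): 21 without the four C3 methyl groups | CCC/C(N)=C/C(=O)C(Cc1c(OCc2ccccc2)cc(OCc2ccccc2)c(CC(C(=O)/C=C(\N)CC)C(=O)CC(=O)OC)c1OCc1ccccc1)C(=O)CC(=O)OC
F5 | step 11 | bis(triketo ester): 22 without the four C3 methyl groups | CCCC(=O)CC(=O)C(Cc1c(OCc2ccccc2)cc(OCc2ccccc2)c(CC(C(=O)CC(=O)CC)C(=O)CC(=O)OC)c1OCc1ccccc1)C(=O)CC(=O)OC
F6 | step 11 | 1,3,5-tris(benzyloxy)-2-(3-butanoyl-2,4,6-trihydroxybenzyl)-4-(2,4,6-trihydroxy-3-propanoylbenzyl)benzene | CCCC(=O)c1c(O)cc(O)c(Cc2c(OCc3ccccc3)cc(OCc3ccccc3)c(Cc3c(O)cc(O)c(C(=O)CC)c3O)c2OCc2ccccc2)c1O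
F7 | step 13 | ketiminium chloride of 25 (C=NH2+ in place of the carbonyl of the butanoyl group on ring B) | CCCC(=O)C1=C(O)C(C)(C)C(O)=C(Cc2c(O)c(CC3=C(O)C(C)(C)C(O)=C(C(=O)CC)C3=O)c(O)c(C(=[NH2+])CCC)c2O)C1=O.[Cl-]
F8 | step 9 | bis(beta-hydroxy ester): 20 with both C4 ketones as secondary alcohols (diastereomer mixture) | CCCc1cc(C(Cc2c(OCc3ccccc3)cc(OCc3ccccc3)c(CC(C(O)C(C)(C)C(=O)OC)c3cc(CC)no3)c2OCc2ccccc2)C(O)C(C)(C)C(=O)OC)on1
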